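**Plan**

- Retrosynthesis: the C3–OH bond and the three O-benzyl bonds are cut first. Ring A is then opened at C7–C8 and C5–C6, which leaves a 2-methyl-4-pyranone-3-carboxylate (rings B and C) and 6,6-dimethyl-δ-valerolactone. The pyranone is cut at O1–C2 and C3–C4 into an arylpropioloyl chloride and methyl acetoacetate.
- Enabling feature: ring A is a 5,7-resorcinol whose C6 carries CH2CH2C(CH3)2OH. C7, C6 and this chain are the carbonyl carbon, the α-carbon and the rest of the δ-lactone; C5 is the ester carbon on C4a; C8 is the 2-methyl carbon of the pyranone.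
- Forward order: ring B is bought; ring C is closed first (C-acylation, then 6-endo-dig oxa-Michael addition); ring A is annulated onto ring C in one flask, and the chain arrives with the lactone.
- End game: benzylation of the 5- and 7-hydroxyls, C3 hydroxylation through the 2,3-epoxide, hydrogenolysis.
- Stereochemistry: the target is achiral. The only stereogenic intermediate, the 2,3-epoxide, is racemic and is consumed in the flask where it forms.

Key step: step 5

Remark: compounds 1, 4 and 7 are taken as commercial; the lactone 9 is made in one step so that the route does not depend on its supply.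

Step 1
Reactants: 1 1-(benzyloxy)-4-ethynylbenzene
Product: 2 3-[4-(benzyloxy)phenyl]prop-2-ynoic acid
Conditions: n-BuLi (1.05 equiv), THF, −78 °C; CO2, −78 → 0 °C; 1 M HCl
Reagents that add atoms: carbon dioxide, O=C=O
Why: Carboxylation of a lithium acetylide is the standard route to arylpropiolic acids, and the acetylenic proton is removed far faster than the aryl benzyl ether is metalated at −78 °C.

Step 2
Reactants: 2 3-[4-(benzyloxy)phenyl]prop-2-ynoic acid
Product: 3 3-[4-(benzyloxy)phenyl]prop-2-ynoyl chloride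
Conditions: (COCl)2 (1.5 equiv), DMF (cat.), CH2Cl2, 0 °C → rt; evaporation, used crude
Reagents that add atoms: oxalyl chloride, O=C(Cl)C(=O)Cl
Why: Acid chloride formation through the Vilsmeier-type chloroiminium species runs cold and without strong acid or base, so the alkyne and the benzyl ether should survive.

Step 3
Reactants: 3 3-[4-(benzyloxy)phenyl]prop-2-ynoyl chloride; 4 methyl acetoacetate
Product: 6 methyl 6-[4-(benzyloxy)phenyl]-2-methyl-4-oxo-4H-pyran-3-carboxylate, via methyl 2-acetyl-5-[4-(benzyloxy)phenyl]-3-oxopent-4-ynoate 5 (not isolated)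
Conditions: 4, MgCl2 (1 equiv), pyridine (2 equiv), CH2Cl2, 0 °C; then 3, 0 °C → rt; 1 M HCl wash; Et3N (cat.), CH2Cl2, rt
Reagents that add atoms: none
Why: Magnesium-chelate C-acylation of the β-keto ester gives the triacylmethane 5, whose acetyl enol oxygen adds to the ynone β-carbon in a 6-endo-dig oxa-Michael closure, the established alkynoyl chloride route to 3-acyl-4-pyranones.

Step 4
Reactants: 7 ethyl 5-oxohexanoate
Product: 9 6,6-dimethyltetrahydro-2H-pyran-2-one, via ethyl 5-hydroxy-5-methylhexanoate 8 (not isolated)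
Conditions: MeMgBr (1.05 equiv), THF, −78 → −20 °C; 1 M HCl; TsOH·H2O (cat.), PhMe, 60 °C
Reagents that add atoms: methylmagnesium bromide, C[Mg]Br
Why: Grignard addition is chemoselective for the ketone over the ester at low temperature, and acid-catalysed lactonisation of the δ-hydroxy ester then closes the gem-dimethyl δ-lactone.

Step 5
Reactants: 6 methyl 6-[4-(benzyloxy)phenyl]-2-methyl-4-oxo-4H-pyran-3-carboxylate; 9 6,6-dimethyltetrahydro-2H-pyran-2-one
Product: 11 2-[4-(benzyloxy)phenyl]-5,7-dihydroxy-6-(3-hydroxy-3-methylbutyl)-4H-chromen-4-one, via methyl 6-[4-(benzyloxy)phenyl]-2-(6-hydroxy-6-methyl-2-oxoheptyl)-4-oxo-4H-pyran-3-carboxylate 10 (not isolated)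
Conditions: LDA (1.1 equiv), THF, −78 °C; 9 (1.1 equiv), −78 °C; LDA (2.3 equiv), −78 → 0 °C; AcOH quench
Reagents that add atoms: none
Why: Proposed new method: LDA removes a proton from the 2-methyl group of 6, which is vinylogous to both the C4 ketone and the C3 ester, and the lithium dienolate adds through its exocyclic carbon to the lactone carbonyl of 9; the lactol alkoxide opens to keto ester 10 (new C7–C8 bond) and sets the tertiary alkoxide free. The further base converts 10 first into the conjugated C8 enolate and then into the C6,C8-dianion, whose more basic C6 carbanion attacks the neighbouring methyl ester; loss of methoxide and enolisation of the triketone give the aromatic 5,7-diol (new C5–C6 bond). The closest known reaction types are the lateral lithiation–acylation of 2-methyl-4-pyranones and the Claisen–Dieckmann sequence of ortho-toluate anions with esters that gives 1,3-dihydroxynaphthalenes; new is their union on a pyranone ester with a lactone as acyl donor. Ring A closes in a 6-exo-trig Dieckmann condensation and no stereocentre is formed. The step needs C-acylation by C6 in place of O-acylation by the C7 enolate oxygen, which dianion formation by the extra base and the irreversible aromatisation should secure; it also needs the chain at C6 and not at C8, which connectivity fixes because O1 already belongs to ring C and the chain carbon is the lactone α-carbon. Adding the lactone to the preformed monoanion at −78 °C before the remaining base should keep enolisation of the lactone by LDA small.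

Step 6
Reactants: 11 2-[4-(benzyloxy)phenyl]-5,7-dihydroxy-6-(3-hydroxy-3-methylbutyl)-4H-chromen-4-one
Product: 12 5,7-bis(benzyloxy)-2-[4-(benzyloxy)phenyl]-6-(3-hydroxy-3-methylbutyl)-4H-chromen-4-one
Conditions: BnBr (2.5 equiv), K2CO3 (4 equiv), Bu4NI (cat.), DMF, 60 °C
Reagents that add atoms: benzyl bromide, BrCc1ccccc1
Why: Williamson etherification with carbonate in DMF should alkylate the acidic 7-hydroxyl quickly and the hydrogen-bonded 5-hydroxyl at 60 °C, while the tertiary alcohol is not ionised and stays free; both phenols are capped because dimethyldioxirane oxidises free resorcinols.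

Step 7
Reactants: 12 5,7-bis(benzyloxy)-2-[4-(benzyloxy)phenyl]-6-(3-hydroxy-3-methylbutyl)-4H-chromen-4-one
Product: 14 5,7-bis(benzyloxy)-2-[4-(benzyloxy)phenyl]-3-hydroxy-6-(3-hydroxy-3-methylbutyl)-4H-chromen-4-one, via racemic cis-2,3-epoxyflavanone 13 (not isolated)
Conditions: dimethyldioxirane (acetone solution, 3 equiv), CH2Cl2, 0 °C → rt; then TsOH·H2O (cat.), CH2Cl2, rt
Reagents that add atoms: dimethyldioxirane, CC1(C)OO1
Why: Dimethyldioxirane epoxidises the C2=C3 bond of fully O-protected flavones, and under acid the epoxide opens at C2 to the aryl- and oxygen-stabilised cation, which loses the C3 proton to give the 3-hydroxyflavone (the epoxidation–rearrangement route to flavonols); the two epoxide stereocentres are racemic and vanish in this step.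

Step 8
Reactants: 14 5,7-bis(benzyloxy)-2-[4-(benzyloxy)phenyl]-3-hydroxy-6-(3-hydroxy-3-methylbutyl)-4H-chromen-4-one
Product: 15 3,5,7-trihydroxy-6-(3-hydroxy-3-methylbutyl)-2-(4-hydroxyphenyl)-4H-chromen-4-one (target)
Conditions: H2 (1 atm), Pd/C (10% palladium on carbon), EtOAc/MeOH, rt
Reagents that add atoms: none
Why: Hydrogenolysis of the three aryl benzyl ethers over palladium on carbon is neutral, so the flavonol enone and the tertiary alcohol should stay intact and acid-induced cyclisation of the carbinol onto a neighbouring phenol is avoided.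

**Compound list**

1 | 1-(benzyloxy)-4-ethynylbenzene | C#Cc1ccc(OCc2ccccc2)cc1 | starting material
2 | 3-[4-(benzyloxy)phenyl]prop-2-ynoic acid | OC(=O)C#Cc1ccc(OCc2ccccc2)cc1 | intermediate
3 | 3-[4-(benzyloxy)phenyl]prop-2-ynoyl chloride | O=C(Cl)C#Cc1ccc(OCc2ccccc2)cc1 | intermediate
4 | methyl acetoacetate | COC(=O)CC(C)=O | starting material
5 | methyl 2-acetyl-5-[4-(benzyloxy)phenyl]-3-oxopent-4-ynoate (formed in the flask, step 3) | COC(=O)C(C(C)=O)C(=O)C#Cc1ccc(OCc2ccccc2)cc1 | intermediate
6 | methyl 6-[4-(benzyloxy)phenyl]-2-methyl-4-oxo-4H-pyran-3-carboxylate | COC(=O)c1c(C)oc(-c2ccc(OCc3ccccc3)cc2)cc1=O | intermediate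
7 | ethyl 5-oxohexanoate | CCOC(=O)CCCC(C)=O | starting material
8 | ethyl 5-hydroxy-5-methylhexanoate (formed in the flask, step 4) | CCOC(=O)CCCC(C)(C)O | intermediate
9 | 6,6-dimethyltetrahydro-2H-pyran-2-one | CC1(C)CCCC(=O)O1 | intermediate
10 | methyl 6-[4-(benzyloxy)phenyl]-2-(6-hydroxy-6-methyl-2-oxoheptyl)-4-oxo-4H-pyran-3-carboxylate (formed in the flask, step 5) | COC(=O)c1c(CC(=O)CCCC(C)(C)O)oc(-c2ccc(OCc3ccccc3)cc2)cc1=O | intermediate
11 | 2-[4-(benzyloxy)phenyl]-5,7-dihydroxy-6-(3-hydroxy-3-methylbutyl)-4H-chromen-4-one | CC(C)(O)CCc1c(O)cc2oc(-c3ccc(OCc4ccccc4)cc3)cc(=O)c2c1O | intermediate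
12 | 5,7-bis(benzyloxy)-2-[4-(benzyloxy)phenyl]-6-(3-hydroxy-3-methylbutyl)-4H-chromen-4-one | CC(C)(O)CCc1c(OCc2ccccc2)cc2oc(-c3ccc(OCc4ccccc4)cc3)cc(=O)c2c1OCc1ccccc1 | intermediate
13 | 4,6-bis(benzyloxy)-1a-[4-(benzyloxy)phenyl]-5-(3-hydroxy-3-methylbutyl)-1a,7a-dihydro-7H-oxireno[2,3-b]chromen-7-one (racemic, cis ring fusion, one enantiomer drawn; formed in the flask, step 7) | CC(C)(O)CCc1c(OCc2ccccc2)cc2O[C@]3(c4ccc(OCc5ccccc5)cc4)O[C@@H]3C(=O)c2c1OCc1ccccc1 | intermediate
14 | 5,7-bis(benzyloxy)-2-[4-(benzyloxy)phenyl]-3-hydroxy-6-(3-hydroxy-3-methylbutyl)-4H-chromen-4-one | CC(C)(O)CCc1c(OCc2ccccc2)cc2oc(-c3ccc(OCc4ccccc4)cc3)c(O)c(=O)c2c1OCc1ccccc1 | intermediate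
15 | 3,5,7-trihydroxy-6-(3-hydroxy-3-methylbutyl)-2-(4-hydroxyphenyl)-4H-chromen-4-one | CC(C)(O)CCc1c(O)cc2oc(-c3ccc(O)cc3)c(O)c(=O)c2c1O | target

**Step count**

Total: 8 steps. Longest linear sequence: 7 steps (steps 1, 2, 3, 5, 6, 7, 8, from alkyne 1); the lactone branch is step 4.

**Steps most likely to fail**

Step 5 (proposed new method). What may go wrong:
- proton transfer from the lactone α-position to the amide base or to the pyranone dienolate in place of acylation;
- ring closure through the C7 enolate oxygen in place of C6;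
- self-condensation of the lithiated pyranone.

The fallback uses established reactions only: ring A comes from a phloroglucinol ether, ring C is closed by the ynone route and the chain is attached by cross-coupling. It sets out from acid chloride 3 and comes back to the route at 12. 5-(Benzyloxy)benzene-1,3-diol is protected with MOMCl and iPr2NEt as 1-(benzyloxy)-3,5-bis(methoxymethoxy)benzene F1. Directed ortho-lithiation between the two MOM ethers (n-BuLi, THF, 0 °C), transmetalation with ZnCl2 and Negishi acylation with 3 under Pd(PPh3)4 catalysis should give the ynone 1-[4-(benzyloxy)-2,6-bis(methoxymethoxy)phenyl]-3-[4-(benzyloxy)phenyl]prop-2-yn-1-one F2. HCl in MeOH removes both MOM groups, and K2CO3 in acetone closes ring C by 6-endo-dig oxa-Michael addition; either phenol gives the same product, 7-(benzyloxy)-2-[4-(benzyloxy)phenyl]-5-hydroxy-4H-chromen-4-one F3. Iodination ortho to the chelated 5-hydroxyl with benzyltrimethylammonium dichloroiodate and CaCO3 in CH2Cl2/MeOH gives 7-(benzyloxy)-2-[4-(benzyloxy)phenyl]-5-hydroxy-6-iodo-4H-chromen-4-one F4. Benzylation (BnBr, K2CO3, DMF) gives 5,7-bis(benzyloxy)-2-[4-(benzyloxy)phenyl]-6-iodo-4H-chromen-4-one F5. Hydroboration of 2-methylbut-3-en-2-ol with 9-BBN (2 equiv, THF) gives 4-(9-borabicyclo[3.3.1]nonan-9-yl)-2-methylbutan-2-ol F6 in the flask. B-alkyl Suzuki–Miyaura coupling of F6 with F5 (PdCl2(dppf), K3PO4, DMF/H2O, 60 °C) then gives 12.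

Step 7. What may go wrong:
- slow epoxidation of the hindered enone double bond next to the 5-benzyloxy group;
- oxidation of benzylic C–H bonds by the excess dioxirane;
- ring contraction of the epoxide during the acid-induced opening.

The fallback replaces electrophilic oxidation by C3 metalation; it sets out from 12 and comes back at 14. LDA (2.5 equiv, one of them taken up by the carbinol) in THF at −78 °C lithiates C3. Trimethyl borate traps the 3-lithioflavone as dimethyl {5,7-bis(benzyloxy)-2-[4-(benzyloxy)phenyl]-6-(3-hydroxy-3-methylbutyl)-4-oxo-4H-chromen-3-yl}boronate F7. Oxidation in the same flask with H2O2 and AcOH gives 14.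

Step 3. What may go wrong:
- addition of chloride or pyridine across the activated triple bond;
- O-acylation of the enolate in place of C-acylation;
- closure of 5 in the 5-exo mode.

The fallback avoids the alkynoyl chloride and brings in the C5=C6 double bond by dehydrogenation; it sets out from methyl acetoacetate 4 and comes back at 6. Commercial (E)-4-(benzyloxy)cinnamic acid is converted with (COCl)2 and DMF (cat.) into (2E)-3-[4-(benzyloxy)phenyl]prop-2-enoyl chloride F8. Acylation of 4 under the MgCl2/pyridine conditions gives methyl (4E)-2-acetyl-5-[4-(benzyloxy)phenyl]-3-oxopent-4-enoate F9. 6-Endo-trig oxa-Michael closure (TsOH cat., PhMe, 80 °C) gives racemic methyl 2-[4-(benzyloxy)phenyl]-6-methyl-4-oxo-3,4-dihydro-2H-pyran-5-carboxylate F10. Dehydrogenation with DDQ in dioxane at reflux, as for flavanones, gives 6.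

**Further compounds**

F1 | step 5 | 1-(benzyloxy)-3,5-bis(methoxymethoxy)benzene | COCOc1cc(OCOC)cc(OCc2ccccc2)c1
F2 | step 5 | 1-[4-(benzyloxy)-2,6-bis(methoxymethoxy)phenyl]-3-[4-(benzyloxy)phenyl]prop-2-yn-1-one | COCOc1cc(OCc2ccccc2)cc(OCOC)c1C(=O)C#Cc1ccc(OCc2ccccc2)cc1
F3 | step 5 | 7-(benzyloxy)-2-[4-(benzyloxy)phenyl]-5-hydroxy-4H-chromen-4-one | O=c1cc(-c2ccc(OCc3ccccc3)cc2)oc2cc(OCc3ccccc3)cc(O)c12
F4 | step 5 | 7-(benzyloxy)-2-[4-(benzyloxy)phenyl]-5-hydroxy-6-iodo-4H-chromen-4-one | O=c1cc(-c2ccc(OCc3ccccc3)cc2)oc2cc(OCc3ccccc3)c(I)c(O)c12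
F5 | step 5 | 5,7-bis(benzyloxy)-2-[4-(benzyloxy)phenyl]-6-iodo-4H-chromen-4-one | O=c1cc(-c2ccc(OCc3ccccc3)cc2)oc2cc(OCc3ccccc3)c(I)c(OCc3ccccc3)c12
F6 | step 5 | 4-(9-borabicyclo[3.3.1]nonan-9-yl)-2-methylbutan-2-ol | CC(C)(O)CCB1C2CCCC1CCC2
F7 | step 7 | dimethyl {5,7-bis(benzyloxy)-2-[4-(benzyloxy)phenyl]-6-(3-hydroxy-3-methylbutyl)-4-oxo-4H-chromen-3-yl}boronate | COB(OC)c1c(-c2ccc(OCc3ccccc3)cc2)oc2cc(OCc3ccccc3)c(CCC(C)(C)O)c(OCc3ccccc3)c2c1=O
F8 | step 3 | (2E)-3-[4-(benzyloxy)phenyl]prop-2-enoyl chloride | O=C(Cl)/C=C/c1ccc(OCc2ccccc2)cc1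
F9 | step 3 | methyl (4E)-2-acetyl-5-[4-(benzyloxy)phenyl]-3-oxopent-4-enoate | COC(=O)C(C(C)=O)C(=O)/C=C/c1ccc(OCc2ccccc2)cc1
F10 | step 3 | methyl 2-[4-(benzyloxy)phenyl]-6-methyl-4-oxo-3,4-dihydro-2H-pyran-5-carboxylate (racemic) | COC(=O)C1=C(C)OC(c2ccc(OCc3ccccc3)cc2)CC1=O
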